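**Plan**

- Retrosynthesis: the lactol is masked as its acetal with (R)-1-phenylethanol and the ring B phenol as a benzyl ether. The ester C–O bond of the seven-membered ring C is cut first, then, in one operation, the diaryl ether C–O bond and the aryl–CHO C–C bond on ring A.
- The double cut rests on ring A: its ether oxygen and its formyl group sit on neighbouring carbons, the formyl carbon lying next to the methoxy-bearing carbon. An aryne spanning these two carbons can take an aryloxy group and a formyl group from the formate ester of the ring B phenol.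
- Forward: the ring A 2-silylaryl triflate 7 comes from orsellinic acid (steps 1–4). The ring B formate 18 comes from methyl 2,4-dihydroxybenzoate (steps 5–12), its five-membered lactol ring closing in step 10. The two are joined in step 13.
- Both allyl groups are then removed, ring C is closed by lactonisation (step 15), and hydrogenolysis frees the phenol and the lactol.
- Stereochemistry: the only stereocentre, the lactol carbon (S), is fixed in step 11 by separating the diastereomeric acetals formed with (R)-1-phenylethanol. The last step breaks the benzylic O–C bond, not the acetal C–O bond, so the configuration is kept.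

Key step: step 13

Assumption: the free lactol of the target is taken to hold its configuration under neutral, aprotic conditions (ring–chain tautomerism needs acid or base), so the last step and its work-up are kept neutral.

**Route**

Step 1
Reactants: 1 orsellinic acid (2,4-dihydroxy-6-methylbenzoic acid)
Product: 2 allyl 2,4-dihydroxy-6-methylbenzoate
Conditions: allyl bromide, KHCO3, DMF, rt
Reagents that add atoms: allyl bromide, C=CCBr
Why: Hydrogencarbonate deprotonates only the carboxylic acid, so SN2 O-alkylation of the carboxylate should give the allyl ester with both phenols untouched, and room temperature avoids decarboxylation of the acid.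

Step 2
Reactants: 2 allyl 2,4-dihydroxy-6-methylbenzoate
Product: 3 allyl 2-hydroxy-4-methoxy-6-methylbenzoate
Conditions: MeI (1.05 equiv), K2CO3, acetone, rt to 40 °C
Reagents that add atoms: iodomethane, CI
Why: Williamson etherification takes place at the 4-hydroxyl because the 2-hydroxyl is held in a hydrogen bond to the ester carbonyl and is much less nucleophilic.

Step 3
Reactants: 3 allyl 2-hydroxy-4-methoxy-6-methylbenzoate
Product: 4 allyl 3-bromo-2-hydroxy-4-methoxy-6-methylbenzoate
Conditions: NBS, i-Pr2NH (10 mol %), CH2Cl2, 0 °C
Reagents that add atoms: N-bromosuccinimide, O=C1CCC(=O)N1Br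
Why: Amine-catalysed electrophilic bromination with NBS is directed ortho to the free phenol, whose only open ortho position is C-3 between the hydroxyl and methoxy groups, and the ionic conditions at 0 °C should leave the allyl double bond alone.

Step 4
Reactants: 4 allyl 3-bromo-2-hydroxy-4-methoxy-6-methylbenzoate
Product: 7 allyl 4-methoxy-6-methyl-2-(trifluoromethylsulfonyloxy)-3-(trimethylsilyl)benzoate, via aryl silyl ether 5 (not isolated), via lithium silylphenoxide 6 (not isolated)
Conditions: HMDS, THF, 70 °C, then evaporation; n-BuLi, THF, −100 °C; Tf2O, −100 °C to rt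
Reagents that add atoms: hexamethyldisilazane, C[Si](C)(C)N[Si](C)(C)C; trifluoromethanesulfonic anhydride, O=S(=O)(OS(=O)(=O)C(F)(F)F)C(F)(F)F
Why: O-silylation followed by bromine–lithium exchange triggers a 1,3 retro-Brook shift of the silyl group from oxygen to C-3, and the lithium phenoxide is trapped as the triflate; at −100 °C the exchange should outrun addition to the allyl ester, which is shielded by two ortho substituents.

Step 5
Reactants: 8 methyl 2,4-dihydroxybenzoate
Product: 9 methyl 4-(allyloxy)-2-hydroxybenzoate
Conditions: allyl bromide (1.05 equiv), K2CO3, acetone, reflux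
Reagents that add atoms: allyl bromide, C=CCBr
Why: Williamson etherification is selective for the more acidic 4-hydroxyl para to the ester, the 2-hydroxyl being chelated to the ester carbonyl.

Step 6
Reactants: 9 methyl 4-(allyloxy)-2-hydroxybenzoate
Product: 10 methyl 4-(allyloxy)-2-(benzyloxy)benzoate
Conditions: BnBr, K2CO3, DMF, 60 °C
Reagents that add atoms: benzyl bromide, BrCc1ccccc1
Why: The chelated 2-hydroxyl is alkylated under more forcing Williamson conditions, which the allyl ether and the methyl ester tolerate.

Step 7
Reactants: 10 methyl 4-(allyloxy)-2-(benzyloxy)benzoate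
Product: 11 methyl 4-(allyloxy)-2-(benzyloxy)-5-formylbenzoate
Conditions: POCl3, DMF, 0 to 80 °C; then H2O
Reagents that add atoms: N,N-dimethylformamide, CN(C)C=O; water, O
Why: Vilsmeier–Haack formylation should attack C-5, para to the benzyloxy and ortho to the allyloxy group, because the only other activated position (C-3) lies between the two ether groups and is shielded.

Step 8
Reactants: 11 methyl 4-(allyloxy)-2-(benzyloxy)-5-formylbenzoate
Product: 13 methyl 4-(allyloxy)-2-(benzyloxy)-5-hydroxybenzoate, via aryl formate 12 (not isolated)
Conditions: 30% H2O2, H2SO4 (cat.), MeOH, rt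
Reagents that add atoms: hydrogen peroxide, OO
Why: In this acid-catalysed Dakin oxidation the electron-rich aryl group, carrying ortho and para alkoxy groups, migrates to oxygen in the peroxide adduct and the aryl formate is methanolysed in the flask, while hydrogen peroxide under these conditions should not epoxidise the allyl ether.

Step 9
Reactants: 13 methyl 4-(allyloxy)-2-(benzyloxy)-5-hydroxybenzoate
Product: 14 methyl 4-(allyloxy)-6-(benzyloxy)-2-formyl-3-hydroxybenzoate
Conditions: MgCl2, Et3N, (CH2O)n, MeCN, reflux; then 1 M HCl
Reagents that add atoms: paraformaldehyde (as formaldehyde), C=O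
Why: In this magnesium-mediated ortho-formylation (Casnati–Skattebøl type) formaldehyde is delivered within the magnesium phenoxide chelate to the only free position ortho to the hydroxyl, and a second equivalent oxidises the benzylic alkoxide to the aldehyde.

Step 10
Reactants: 14 methyl 4-(allyloxy)-6-(benzyloxy)-2-formyl-3-hydroxybenzoate
Product: 15 5-(allyloxy)-7-(benzyloxy)-3,4-dihydroxy-2-benzofuran-1(3H)-one (racemic lactol)
Conditions: LiOH, THF/H2O, rt; then 1 M HCl
Reagents that add atoms: lithium hydroxide, [Li+].[OH-]
Why: Saponification of the methyl ester is assisted by the neighbouring formyl group, and on acidification the 2-formylbenzoic acid closes to the five-membered lactol by 5-exo-trig addition of the carboxyl oxygen to the aldehyde, the new centre being racemic at this point.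

Step 11
Reactants: 15 5-(allyloxy)-7-(benzyloxy)-3,4-dihydroxy-2-benzofuran-1(3H)-one; 16 (R)-1-phenylethanol (3 equiv)
Product: 17 (3S)-5-(allyloxy)-7-(benzyloxy)-4-hydroxy-3-[(1R)-1-phenylethoxy]-2-benzofuran-1(3H)-one
Conditions: PPTS (10 mol %), 4 Å molecular sieves, toluene, 60 °C; chromatographic separation of the epimers
Reagents that add atoms: none
Why: Acid-catalysed acetal exchange through the phthalidyl oxocarbenium ion should give both C-3 epimers, which are diastereomers because of the (R)-1-phenylethyl group; the 3S epimer 17 is isolated by chromatography (configuration to be confirmed by crystallography) and the other C-3 epimer is returned to the same conditions for re-equilibration, so the stereocentre is set by separation and not by induction.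

Step 12
Reactants: 17 (3S)-5-(allyloxy)-7-(benzyloxy)-4-hydroxy-3-[(1R)-1-phenylethoxy]-2-benzofuran-1(3H)-one
Product: 18 (3S)-5-(allyloxy)-7-(benzyloxy)-4-(formyloxy)-3-[(1R)-1-phenylethoxy]-2-benzofuran-1(3H)-one
Conditions: acetic formic anhydride (preformed), pyridine, CH2Cl2, −20 to 0 °C
Reagents that add atoms: acetic formic anhydride, CC(=O)OC=O
Why: O-Formylation of the phenol with the mixed anhydride goes at the formyl carbon, the more electrophilic and less hindered carbonyl, under mild conditions that leave the acetal untouched.

Step 13
Reactants: 7 allyl 4-methoxy-6-methyl-2-(trifluoromethylsulfonyloxy)-3-(trimethylsilyl)benzoate; 18 (3S)-5-(allyloxy)-7-(benzyloxy)-4-(formyloxy)-3-[(1R)-1-phenylethoxy]-2-benzofuran-1(3H)-one (1.5 equiv)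
Product: 21 allyl 2-{[(3S)-5-(allyloxy)-7-(benzyloxy)-1-oxo-3-[(1R)-1-phenylethoxy]-1,3-dihydro-2-benzofuran-4-yl]oxy}-3-formyl-4-methoxy-6-methylbenzoate, via aryne 19 (not isolated), via aryl cesium adduct 20 (not isolated)
Conditions: CsF (3 equiv), 18-crown-6, THF, 0 °C to rt; 7 added slowly to 18
Reagents that add atoms: none
Why: Proposed new method: CsF removes the silyl group of 7 and triflate leaves to give aryne 19; a small amount of the cesium phenoxide of 17, set free when fluoride attacks the formyl carbon of 18, adds to the aryne carbon beside the ester, and the aryl cesium 20 so formed takes the formyl group from a further molecule of 18, which returns the phenoxide and carries a chain whose net result is insertion of the aryne into the ArO–CHO bond. The closest known reaction types are three-component aryne couplings in which a heteroatom nucleophile adds and the aryl anion is caught by a carbonyl electrophile (aldehydes, CO2) and the insertion of arynes into the C–O bond of carboxylic acids; an aryl formate as combined aryloxy and formyl donor has not been shown. No ring is closed and no stereocentre is formed. The step needs the phenoxide to add at the aryne carbon remote from the methoxy group; the methoxy group distorts the aryne and stabilises the developing anion on the carbon next to it, and this should outweigh the smaller opposite pull of the ester. It also needs 20 to be formylated before it is protonated or attacks another carbonyl group, which the unhindered, strongly electrophilic formate, kept in excess in aprotic THF, should favour over the lactone and the shielded allyl ester. The acetal centre of ring B should pass unchanged because no acid is present, the lactone C–O bond lies in the plane of ring B where the ortho phenoxide cannot expel it, and the exocyclic alkoxide is a poor leaving group.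

Step 14
Reactants: 21 allyl 2-{[(3S)-5-(allyloxy)-7-(benzyloxy)-1-oxo-3-[(1R)-1-phenylethoxy]-1,3-dihydro-2-benzofuran-4-yl]oxy}-3-formyl-4-methoxy-6-methylbenzoate
Product: 22 3-formyl-2-{[(3S)-7-(benzyloxy)-5-hydroxy-1-oxo-3-[(1R)-1-phenylethoxy]-1,3-dihydro-2-benzofuran-4-yl]oxy}-4-methoxy-6-methylbenzoic acid
Conditions: Pd(PPh3)4 (5 mol %), N-methylaniline, THF, rt
Reagents that add atoms: none
Why: In this Tsuji–Trost deallylation zerovalent palladium ionises the allyl ester and the allyl aryl ether to π-allyl complexes that N-methylaniline captures, under neutral conditions that should spare the aldehyde, the benzyl ether and the acetal.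

Step 15
Reactants: 22 3-formyl-2-{[(3S)-7-(benzyloxy)-5-hydroxy-1-oxo-3-[(1R)-1-phenylethoxy]-1,3-dihydro-2-benzofuran-4-yl]oxy}-4-methoxy-6-methylbenzoic acid
Product: 23 (1S)-4-(benzyloxy)-10-methoxy-8-methyl-3,7-dioxo-1-[(1R)-1-phenylethoxy]-1,3-dihydro-7H-isobenzofuro[4,5-b][1,4]benzodioxepine-11-carbaldehyde
Conditions: DCC, DMAP (cat.), CH2Cl2, rt
Reagents that add atoms: none
Why: In this Steglich-type lactonisation the O-acylisourea of the hindered benzoic acid is attacked by the phenol held ortho on the diaryl ether, closing the seven-membered ring C (7-exo-trig), the standard closure of depsidones from 2-(2-hydroxyaryloxy)benzoic acids.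

Step 16
Reactants: 23 (1S)-4-(benzyloxy)-10-methoxy-8-methyl-3,7-dioxo-1-[(1R)-1-phenylethoxy]-1,3-dihydro-7H-isobenzofuro[4,5-b][1,4]benzodioxepine-11-carbaldehyde
Product: 24 (1S)-1,4-dihydroxy-10-methoxy-8-methyl-3,7-dioxo-1,3-dihydro-7H-isobenzofuro[4,5-b][1,4]benzodioxepine-11-carbaldehyde (target)
Conditions: H2 (1 atm), 10% Pd/C, EtOAc, rt; neutral work-up
Reagents that add atoms: none
Why: Hydrogenolysis cleaves the two benzylic C–O bonds (benzyl ether and 1-phenylethyl acetal) on palladium; because the bond broken in the acetal is the O–CH(CH3)Ph bond, the configuration at the lactol carbon is retained, and ethyl acetate at 1 atm should keep reduction of the doubly ortho-substituted aldehyde slow.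

**Compound list**

1 | orsellinic acid (2,4-dihydroxy-6-methylbenzoic acid) | Cc1cc(O)cc(O)c1C(=O)O | starting material
2 | allyl 2,4-dihydroxy-6-methylbenzoate | C=CCOC(=O)c1c(C)cc(O)cc1O | intermediate
3 | allyl 2-hydroxy-4-methoxy-6-methylbenzoate | C=CCOC(=O)c1c(C)cc(OC)cc1O | intermediate
4 | allyl 3-bromo-2-hydroxy-4-methoxy-6-methylbenzoate | C=CCOC(=O)c1c(C)cc(OC)c(Br)c1O | intermediate
5 | allyl 3-bromo-4-methoxy-6-methyl-2-(trimethylsilyloxy)benzoate (not isolated) | C=CCOC(=O)c1c(C)cc(OC)c(Br)c1O[Si](C)(C)C | intermediate
6 | lithium 2-(allyloxycarbonyl)-5-methoxy-3-methyl-6-(trimethylsilyl)phenoxide (not isolated) | [Li+].C=CCOC(=O)c1c(C)cc(OC)c([Si](C)(C)C)c1[O-] | intermediate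
7 | allyl 4-methoxy-6-methyl-2-(trifluoromethylsulfonyloxy)-3-(trimethylsilyl)benzoate (ring A aryne precursor) | C=CCOC(=O)c1c(C)cc(OC)c([Si](C)(C)C)c1OS(=O)(=O)C(F)(F)F | intermediate
8 | methyl 2,4-dihydroxybenzoate | COC(=O)c1ccc(O)cc1O | starting material
9 | methyl 4-(allyloxy)-2-hydroxybenzoate | COC(=O)c1ccc(OCC=C)cc1O | intermediate
10 | methyl 4-(allyloxy)-2-(benzyloxy)benzoate | COC(=O)c1ccc(OCC=C)cc1OCc1ccccc1 | intermediate
11 | methyl 4-(allyloxy)-2-(benzyloxy)-5-formylbenzoate | COC(=O)c1cc(C=O)c(OCC=C)cc1OCc1ccccc1 | intermediate
12 | methyl 4-(allyloxy)-2-(benzyloxy)-5-(formyloxy)benzoate (not isolated) | COC(=O)c1cc(OC=O)c(OCC=C)cc1OCc1ccccc1 | intermediate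
13 | methyl 4-(allyloxy)-2-(benzyloxy)-5-hydroxybenzoate | COC(=O)c1cc(O)c(OCC=C)cc1OCc1ccccc1 | intermediate
14 | methyl 4-(allyloxy)-6-(benzyloxy)-2-formyl-3-hydroxybenzoate | COC(=O)c1c(C=O)c(O)c(OCC=C)cc1OCc1ccccc1 | intermediate
15 | 5-(allyloxy)-7-(benzyloxy)-3,4-dihydroxy-2-benzofuran-1(3H)-one (racemic lactol) | O=C1OC(O)c2c(O)c(OCC=C)cc(OCc3ccccc3)c21 | intermediate
16 | (R)-1-phenylethanol | C[C@@H](O)c1ccccc1 | starting material
17 | (3S)-5-(allyloxy)-7-(benzyloxy)-4-hydroxy-3-[(1R)-1-phenylethoxy]-2-benzofuran-1(3H)-one | Oc1c(OCC=C)cc(OCc2ccccc2)c2c1[C@@H](O[C@H](C)c1ccccc1)OC2=O | intermediate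
18 | (3S)-5-(allyloxy)-7-(benzyloxy)-4-(formyloxy)-3-[(1R)-1-phenylethoxy]-2-benzofuran-1(3H)-one (ring B aryl formate) | O=COc1c(OCC=C)cc(OCc2ccccc2)c2c1[C@@H](O[C@H](C)c1ccccc1)OC2=O | intermediate
19 | allyl 2,3-didehydro-4-methoxy-6-methylbenzoate (ring A aryne, not isolated) | C=CCOC(=O)C1=C(C)C=C(OC)C#C1 | intermediate
20 | cesium aryl adduct of the phenoxide of 17 with 19, anion on the carbon next to the methoxy group (not isolated) | [Cs+].C=CCOC(=O)c1c(C)cc(OC)[c-]c1Oc1c(OCC=C)cc(OCc2ccccc2)c2c1[C@@H](O[C@H](C)c1ccccc1)OC2=O | intermediate
21 | allyl 2-{[(3S)-5-(allyloxy)-7-(benzyloxy)-1-oxo-3-[(1R)-1-phenylethoxy]-1,3-dihydro-2-benzofuran-4-yl]oxy}-3-formyl-4-methoxy-6-methylbenzoate | C=CCOC(=O)c1c(C)cc(OC)c(C=O)c1Oc1c(OCC=C)cc(OCc2ccccc2)c2c1[C@@H](O[C@H](C)c1ccccc1)OC2=O | intermediate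
22 | 3-formyl-2-{[(3S)-7-(benzyloxy)-5-hydroxy-1-oxo-3-[(1R)-1-phenylethoxy]-1,3-dihydro-2-benzofuran-4-yl]oxy}-4-methoxy-6-methylbenzoic acid | OC(=O)c1c(C)cc(OC)c(C=O)c1Oc1c(O)cc(OCc2ccccc2)c2c1[C@@H](O[C@H](C)c1ccccc1)OC2=O | intermediate
23 | (1S)-4-(benzyloxy)-10-methoxy-8-methyl-3,7-dioxo-1-[(1R)-1-phenylethoxy]-1,3-dihydro-7H-isobenzofuro[4,5-b][1,4]benzodioxepine-11-carbaldehyde | COc1cc(C)c2c(c1C=O)Oc1c(cc(OCc4ccccc4)c3c1[C@@H](O[C@H](C)c5ccccc5)OC3=O)OC2=O | intermediate
24 | (1S)-1,4-dihydroxy-10-methoxy-8-methyl-3,7-dioxo-1,3-dihydro-7H-isobenzofuro[4,5-b][1,4]benzodioxepine-11-carbaldehyde (CNP0216483.1) | COc1cc(C)c2c(c1C=O)Oc1c(cc(O)c3c1[C@@H](O)OC3=O)OC2=O | target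

**Step count and risks**

Total: 16 steps. Longest linear sequence: 12 steps (steps 5–16, from methyl 2,4-dihydroxybenzoate); the ring A branch is 4 steps before the junction.

Steps most likely to fail:

1. Step 13 (proposed new method). Fluoride may decarbonylate the formate and so destroy the formyl donor. The aryl anion may be protonated before formyl transfer, by adventitious proton sources or by the acetal C–H, which would give the formyl-free diaryl ether. The phenoxide may also add at the wrong aryne carbon. The fallback uses known chemistry, sets out from ester 3 and phenol 17, and comes back to the route at 21. Rieche formylation of 3 (Cl2CHOMe, TiCl4, CH2Cl2, 0 °C), directed ortho to the phenol, should give allyl 3-formyl-2-hydroxy-4-methoxy-6-methylbenzoate F1. Treatment with SO2F2 and NMe4F in DMF should convert it, through allyl 2-(fluorosulfonyloxy)-3-formyl-4-methoxy-6-methylbenzoate F2, into allyl 2-fluoro-3-formyl-4-methoxy-6-methylbenzoate F3; this is a deoxyfluorination by nucleophilic aromatic substitution, activated by the ortho formyl and ester groups. F3 and 17 with K2CO3 in DMF at 60 °C should then give 21 by nucleophilic aromatic substitution of fluoride.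

2. Step 16. The ring A aldehyde may be over-reduced while the secondary benzylic acetal is cleaved only slowly, and the freed lactol may epimerise by ring–chain tautomerism if traces of acid or base are present. The fallback sets out from 23 and comes back at 24 without hydrogen: BCl3 with pentamethylbenzene in CH2Cl2 at −78 °C should ionise both benzylic C–O bonds. The benzyl and 1-phenylethyl cations are captured by pentamethylbenzene, and the lactol oxygen stays on its carbon because the phthalidyl cation is the less stable alternative. This fallback makes no new compound (F0); the methyl ether next to the formyl group is the group to watch, so the reaction is quenched cold.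

3. Step 9. Electrophilic attack at the position flanked by the phenol and the ester may be sluggish, and the phenol may be O-alkylated by formaldehyde on long heating. The fallback sets out from 13 and comes back at 14 by directed metalation. MOMCl and i-Pr2NEt in CH2Cl2 should give methyl 4-(allyloxy)-2-(benzyloxy)-5-(methoxymethoxy)benzoate F4. TMP2Mg·2LiCl in THF at 0 °C should magnesiate the position between the ester and the MOM ether, and DMF should then give methyl 4-(allyloxy)-6-(benzyloxy)-2-formyl-3-(methoxymethoxy)benzoate F5. Aqueous HCl in THF at 40 °C removes the MOM group to give 14.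

Further compounds
F1 | step 13 | allyl 3-formyl-2-hydroxy-4-methoxy-6-methylbenzoate | C=CCOC(=O)c1c(C)cc(OC)c(C=O)c1O
F2 | step 13 | allyl 2-(fluorosulfonyloxy)-3-formyl-4-methoxy-6-methylbenzoate | C=CCOC(=O)c1c(C)cc(OC)c(C=O)c1OS(=O)(=O)F
F3 | step 13 | allyl 2-fluoro-3-formyl-4-methoxy-6-methylbenzoate | C=CCOC(=O)c1c(C)cc(OC)c(C=O)c1F
F0 | step 16 | none | none
F4 | step 9 | methyl 4-(allyloxy)-2-(benzyloxy)-5-(methoxymethoxy)benzoate | COCOc1cc(C(=O)OC)c(OCc2ccccc2)cc1OCC=C
F5 | step 9 | methyl 4-(allyloxy)-6-(benzyloxy)-2-formyl-3-(methoxymethoxy)benzoate | COCOc1c(C=O)c(C(=O)OC)c(OCc2ccccc2)cc1OCC=C
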